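## Structural features

The target has one ring, a 2-methoxy-1,4-benzoquinone, numbered here C1(=O), C2(OCH3), C3(H), C4(=O), C5(CH3), C6(alkyl). C6 carries a saturated chain C1'–C17': eight unbranched methylenes (C1'–C8'), then methyl-bearing carbons at C9', C11', C13' and C15', and an ethyl terminus (C16'–C17'). The four stereocentres (9'R, 11'R, 13'S, 15'S) stand in 1,3-relationships, each pair separated by one CH2, and are all syn; the change from R to S is only a consequence of the CIP priorities. They lie eight methylenes away from the ring, so the ring cannot relay stereochemical information, and each centre must be set by a reagent or a catalyst. None is epimerisable in the finished chain, but all intermediates are oils, so the purity of each new C–CH3 centre has to be secured when it is made. The quinone is the fragile part (electrophilic at C3, reducible, sensitive to base and nucleophiles) and is therefore made last, after all organometallic and hydrogenation chemistry. The real difficulties are the four remote syn methyl centres and the regiospecific placing of O, OCH3, CH3 and alkyl around the ring. The key step exploits the fact that oxygen on C2 and C4, carbon substituents on C5 and C6, and an oxidised C1 form the pattern of a 5-alkyl-4-methylresorcinol that bore a carboxyl on C1. The bond C1–C6 is made by an aldol reaction between the α-carbon of a dioxinone (C1, with the masked carboxyl) and the chain ketone (C6), and aromatisation then fixes all four ring substituents at once.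

## Logic of the disconnections

33 ⇒ 32. The O–CH3 bond at C2 is cut. That oxygen is the enolic oxygen of a vinylogous acid, so it can be methylated last with methanol and acid. The gain is that no methyl ether has to survive or be differentiated during the oxidation. The forward step must favour the para-quinone ether over the ortho-quinone isomer, which equilibrating acid conditions should ensure.

32 ⇒ 31. The C1=O bond is removed, leaving C1–H. The para-quinone oxygen can be introduced by radical oxidation para to the C4 hydroxyl. The gain is a simple, robust resorcinol as the last aromatic intermediate. The forward step must attack C1 and not C3.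

31 ⇒ 29 (through 30). C1–H is exchanged for the C1–carboxyl bond, and the carboxyl and the C2 oxygen are tied together as an acetonide. The carboxyl is the remnant of the polyketide terminus that makes the ring synthesis possible. The forward step needs hydrolysis and decarboxylation without air oxidation of the electron-rich ring.

29 ⇒ 27. The ring bond C1–C6 is cut and water is added back across C6. This turns a pentasubstituted arene into an acyclic masked triketo acid whose connectivity alone encodes the substitution pattern. The forward step must be a C–C aldol reaction and not an O-cyclisation.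

27 ⇒ 25 + 21. The bond between the methyl-bearing carbon (future C5) and the chain carbonyl (future C6) is cut. This separates the whole chiral chain, as an acyl donor, from a small achiral nucleophile. The acyl donor is 21 and not an acid chloride, because its chelated tetrahedral adduct does not release the acidic triketone while the dianion is still present. The forward step needs C-acylation at the terminal, methyl-substituted carbon of dianion 26.

25 ⇒ 22 + 23. The bond between the ring-bound methylene (future C3) and the ketone carbon (future C4) is cut. Both pieces are commercial. The forward step needs γ-selective acylation of dienolate 24.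

21 ⇒ 19. The amide C–N bond is cut; the demand is only a clean activation of the acid.

19 ⇒ 18 ⇒ 14 + 15. Two hydrogens are removed across C6'–C7', and the resulting double bond is cut. One olefination then attaches C1'–C6' and the carboxyl carbon (future C6) to the chiral fragment. The geometry of the alkene is irrelevant; the hydrogenation must not move the double bond towards C9'.

14 ⇒ 13. The C9'–CH3 bond is cut, which removes one stereocentre and leaves an enethioate acceptor. The forward step needs catalyst-controlled face selectivity that overrides the existing centres.

13 ⇒ 11 + 2 (through 12). The C7'=C8' double bond is cut. This two-carbon extension regenerates the acceptor for the next methyl; the forward step needs (E) geometry.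

11 ⇒ 10. The C11'–CH3 bond is cut, the same cut one unit further along, with the same demand.

10 ⇒ 8 + 2 (through 9). The C9'=C10' double bond is cut.

8 ⇒ 7. The C13'–CH3 bond is cut.

7 ⇒ 5 + 2 (through 6). The C11'=C12' double bond is cut.

5 ⇒ 4. The C15'–CH3 bond is cut. This first addition sets the absolute configuration of the whole chain, so it needs high enantioface selectivity on a small substrate.

4 ⇒ 3 and 2 ⇒ 1. The C–S bonds are cut, leading to two commercial acids and ethanethiol.

## Other disconnections considered

Alternative 1: The cut lies in the side chain and not in the ring. The segment C10'–C15' with the methyls on C11', C13' and C15' is traced to lactone A2, (3S,5R,7R)-3,5,7-trimethyloxepan-2-one. Its carbonyl carbon corresponds to C10', and its ring oxygen sits where the C15'–C16' bond will be. A2 comes from the meso ketone A1, all-cis-2,4,6-trimethylcyclohexanone, by oxygen insertion into one of its two enantiotopic C(=O)–CH(CH3) bonds.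
- Forward key step: a Baeyer–Villiger enzyme of the cyclohexanone monooxygenase type, with O2 and recycled NADPH, would convert A1 into one enantiomer of A2, the migrating carbon keeping its configuration.
- In its favour: three of the four methyl-bearing carbons would be fixed in one catalytic operation from a cheap, flat aromatic precursor. Their relative configuration is inherited from the all-cis ketone and not built up over successive additions. The oxidant is air.
- Against it here:
  - C7 of A2 bears oxygen and not carbon. Mapping A2 onto the target (C3→C11', C5→C13', C7→C15') shows that ethyl must replace that oxygen with net retention to keep the all-syn array. The obvious SN2 displacement of a secondary sulfonate by an ethyl cuprate inverts and competes with elimination, so an extra inversion would be needed.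
  - 2,6-Disubstituted cyclohexanones are demanding substrates for such enzymes, so conversion and selectivity are open questions.
  - C9' and the whole C1'–C9' segment still need a separate asymmetric C–C construction.
  - Nothing is said about the ring, so the aromatisation endgame of the chosen plan would still be required.
- Comparison:
  - Structure: it answers only the chain problem.
  - Mechanism: one enzyme-controlled desymmetrisation replaces several catalyst-controlled additions. For the relative configuration of three centres this is the better guarantee, and on this point the alternative is superior.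
  - Step economy: A2 would be reached in about two steps, against five for 11. The lactone opening, the oxygen-to-ethyl exchange in the correct sense and the extra method for C9' are expected to use up that advantage. Overall it is judged no shorter and less certain.

Alternative 2: The cuts are the four backbone bonds C15'–C16', C13'–C14', C11'–C12' and C9'–C10', with C8' as a carbon–metal terminus. The synthon is A5, (2S,4S,6S,8S)-1-iodo-2,4,6,8-tetramethyldecane, which is C8'–C17' with all four methyls.
- Forward key step: the ethyl groups of diethylzinc A3 would be extended by four successive 1,2-insertions of propene A4. The insertions take place at a cationic zirconium centre made from enantiopure ethylenebis(4,5,6,7-tetrahydro-1-indenyl)zirconium dichloride and methylaluminoxane, with the chains shuttling between zinc and zirconium. Iodine then cleaves the C8'–Zn bond to give A5.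
- In its favour: this is the most step-economical entry conceivable. Four C–C bonds and four stereocentres come from two commodity chemicals in one pot, against nine steps (1–9) to reach 14 in the chosen route. Enantiomorphic-site control by a C2-symmetric metallocene suits an isotactic array, and the primary iodide at C8' is an ideal coupling handle.
- Against it:
  - Chain growth is statistical, so the tetramer would be one member of a series of homologues that differ by C3 units and would need fractional distillation or preparative GC.
  - Site control is relayed through the growing chain and is expected to be weakest for the first insertions into short alkyls, which is exactly the regime needed here. The diastereomeric purity of an inseparable oily hydrocarbon is therefore doubtful.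
  - 2,1-Insertions and β-hydride elimination add by-products.
  - Pyrophoric A3, methylaluminoxane and pressurised A4 make it the least safe option.
- Comparison:
  - Structure: like alternative 1 it addresses only the chain. It would feed the same acid 19 after coupling, and hence the same key step.
  - Mechanism: both plans rely on repeated catalyst-controlled addition to the same prochiral face. The chosen plan does this one bond at a time, with purification and analysis after each.
  - Step economy: clearly better for the alternative. Fidelity of chain length and configuration is clearly better for the chosen plan.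

Alternative 3: The ring is cut at C4–C5 and, one step further back, at C1–C6. The hydroquinone A8, 2-methoxy-5-methyl-6-[(9R,11R,13S,15S)-9,11,13,15-tetramethylheptadecyl]benzene-1,4-diol, is traced to the cyclobutenone A7, 4-hydroxy-3-methoxy-4-[(2E,12R,14R,16S,18S)-12,14,16,18-tetramethylicos-2-en-3-yl]cyclobut-2-en-1-one. A7 is the 1,2-adduct of an alkenyl-lithium with A6, 3-methoxycyclobut-3-ene-1,2-dione.
- Forward key step: heating A7 in toluene (about 110 °C) would open the four-membered ring in a conrotatory sense, the hydroxyl turning outward, to a dienylketene. The ketene carbon (C4) closes onto the propenyl CH (C5) in a 6π electrocyclisation, and the cyclohexadienone tautomerises to A8. Mild oxidation (air, Ag2O or FeCl3) would then give 33.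
- In its favour: every ring substituent is placed by the connectivity of A7, so no regiochemical question arises. The methoxy group is present from the start, so the decarboxylation, the nitrosodisulfonate oxidation and the late methylation all disappear. The conditions are neutral and thermal, and the plan is convergent. On the ring endgame it is the better plan: two operations from A7 to 33, against four from 27.
- Against it:
  - The alkenyl-lithium must be a 3-metallated (E)-alk-2-ene carrying the whole chiral chain. Making its halide precursor regio- and stereoselectively is an open sub-problem: hydrometallation of a methyl/alkyl alkyne discriminates poorly between the two termini, and ketone-derived vinyl iodides form as regio- and E/Z mixtures. The difficulty is moved and not removed.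
  - A6 is less accessible than dialkyl squarates, and its two carbonyls must be differentiated in the addition.
  - The tertiary allylic alcohol A7 is acid-labile.
- Comparison:
  - Structure: both plans build the same ring and need the same chiral chain, so the stereochemical burden is equal.
  - Mechanism: a pericyclic ring expansion with regiochemistry encoded by connectivity stands against a polar aldol reaction with regiochemistry encoded by chain length. Both are unambiguous.
  - Step economy: about equal overall, because an alkyne or vinyl halide synthesis replaces amide formation and acylation while the endgame is shorter. The chosen plan is preferred because each of its steps uses an established substrate class, which the alkenyl-metal needed for A7 does not.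

Key step: step 15

Remarks and assumptions (chemistry only):
- Atom-by-atom mapping of 27 and 29 onto 33 shows both structures to be consistent with the target, so they are used unchanged. The points checked were the eight methylenes between the chain ketone and the first methyl-bearing carbon, the configuration 9'R,11'R,13'S,15'S, and the carboxyl on C1. Compound 27 is used as the mixture of epimers at the carbon between the two ketones.
- Assumption: the (S,RFe) enantiomer of the ferrocenyl diphosphine is taken to deliver methyl to the face of the (E)-enethioates that gives the (S)-configured β-carbon. The sense is purely catalyst-controlled, so the mirror-image ligand would be used in all four additions if a check of the rotation of 5 showed the antipode.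
- Aldehydes 6, 9, 12 and 17 are carried forward as dried crude solutions and are not purified.
- Compounds 31–33 are named with the ring numbering defined under "Structural features".

## Steps

Step 1
Reactants: 1 2-(diethoxyphosphoryl)acetic acid
Product: 2 S-ethyl 2-(diethoxyphosphoryl)ethanethioate
Conditions: EtSH, N,N'-dicyclohexylcarbodiimide, DMAP (cat.), CH2Cl2, 0 °C → rt
Reagents that add atoms: ethanethiol, CCS
Why: Steglich thioesterification: the carbodiimide activates the acid as its O-acylisourea and DMAP relays the acyl group to the thiol; this gives the Horner–Wadsworth–Emmons reagent for steps 4, 6 and 8.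

Step 2
Reactants: 3 (E)-pent-2-enoic acid
Product: 4 S-ethyl (E)-pent-2-enethioate
Conditions: EtSH (1.05 equiv), N,N'-dicyclohexylcarbodiimide, DMAP (cat.), CH2Cl2, 0 °C
Reagents that add atoms: ethanethiol, CCS
Why: The same Steglich thioesterification; low temperature and about one equivalent of thiol keep conjugate addition of the thiol in check, and the (E) geometry of 3 is carried over unchanged.

Step 3
Reactants: 4 S-ethyl (E)-pent-2-enethioate
Product: 5 S-ethyl (S)-3-methylpentanethioate
Conditions: MeMgBr (1.2 equiv), CuBr·SMe2 (1 mol%), (S)-1-[(RFe)-2-(diphenylphosphino)ferrocenyl]ethyldicyclohexylphosphine (1.2 mol%), t-BuOMe, −75 °C; MeOH then aq. NH4Cl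
Reagents that add atoms: methylmagnesium bromide, C[Mg]Br
Why: Copper-catalysed asymmetric conjugate addition of a Grignard reagent to an (E)-α,β-unsaturated thioester; the chiral diphosphine–CuBr complex selects one enantioface and sets C3 of 5 (future C15') as S. The thioester is chosen because it is more electrophilic than an oxo-ester and can later be reduced cleanly to the aldehyde.

Step 4
Reactants: 5 S-ethyl (S)-3-methylpentanethioate; 2 S-ethyl 2-(diethoxyphosphoryl)ethanethioate
Product: 7 S-ethyl (2E,5S)-5-methylhept-2-enethioate, via (S)-3-methylpentanal 6 (not isolated)
Conditions: i-Bu2AlH, CH2Cl2, −78 °C; aq. potassium sodium tartrate, cold dilute NaOH wash, dry; then 2, LiCl, DBU, MeCN, 0 °C → rt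
Reagents that add atoms: none
Why: i-Bu2AlH stops at the aldehyde oxidation level at −78 °C (stable aluminium hemithioacetal), and the volatile aldehyde 6 is olefinated directly under Masamune–Roush Horner–Wadsworth–Emmons conditions, which give the (E)-enethioate. The β-stereocentre of 6 is not enolisable, and the NaOH wash removes ethanethiol that could otherwise add to 7.

Step 5
Reactants: 7 S-ethyl (2E,5S)-5-methylhept-2-enethioate
Product: 8 S-ethyl (3S,5S)-3,5-dimethylheptanethioate
Conditions: MeMgBr (1.2 equiv), CuBr·SMe2 (1 mol%), (S)-1-[(RFe)-2-(diphenylphosphino)ferrocenyl]ethyldicyclohexylphosphine (1.2 mol%), t-BuOMe, −75 °C; MeOH then aq. NH4Cl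
Reagents that add atoms: methylmagnesium bromide, C[Mg]Br
Why: Second catalyst-controlled conjugate addition; the same ligand enantiomer delivers methyl to the same face as in step 3, so the new C3 methyl is syn to the C5 methyl (future C13' and C15'). The remote δ-stereocentre has little influence, so the catalyst decides the outcome.

Step 6
Reactants: 8 S-ethyl (3S,5S)-3,5-dimethylheptanethioate; 2 S-ethyl 2-(diethoxyphosphoryl)ethanethioate
Product: 10 S-ethyl (2E,5S,7S)-5,7-dimethylnon-2-enethioate, via (3S,5S)-3,5-dimethylheptanal 9 (not isolated)
Conditions: i-Bu2AlH, CH2Cl2, −78 °C; aq. potassium sodium tartrate, cold dilute NaOH wash, dry; then 2, LiCl, DBU, MeCN, 0 °C → rt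
Reagents that add atoms: none
Why: The same reduction and Horner–Wadsworth–Emmons homologation as in step 4; neither stereocentre is α to a carbonyl, so both are configurationally safe.

Step 7
Reactants: 10 S-ethyl (2E,5S,7S)-5,7-dimethylnon-2-enethioate
Product: 11 S-ethyl (3S,5S,7S)-3,5,7-trimethylnonanethioate
Conditions: MeMgBr (1.2 equiv), CuBr·SMe2 (1 mol%), (S)-1-[(RFe)-2-(diphenylphosphino)ferrocenyl]ethyldicyclohexylphosphine (1.2 mol%), t-BuOMe, −75 °C; MeOH then aq. NH4Cl
Reagents that add atoms: methylmagnesium bromide, C[Mg]Br
Why: Third catalyst-controlled conjugate addition with the same ligand sets C3 (future C11') syn to the existing methyls; the diastereomer ratio can be checked by GC or 13C NMR before going on.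

Step 8
Reactants: 11 S-ethyl (3S,5S,7S)-3,5,7-trimethylnonanethioate; 2 S-ethyl 2-(diethoxyphosphoryl)ethanethioate
Product: 13 S-ethyl (2E,5S,7S,9S)-5,7,9-trimethylundec-2-enethioate, via (3S,5S,7S)-3,5,7-trimethylnonanal 12 (not isolated)
Conditions: i-Bu2AlH, CH2Cl2, −78 °C; aq. potassium sodium tartrate, cold dilute NaOH wash, dry; then 2, LiCl, DBU, MeCN, 0 °C → rt
Reagents that add atoms: none
Why: Third reduction and Horner–Wadsworth–Emmons homologation, the same chemistry as in steps 4 and 6.

Step 9
Reactants: 13 S-ethyl (2E,5S,7S,9S)-5,7,9-trimethylundec-2-enethioate
Product: 14 S-ethyl (3S,5S,7S,9S)-3,5,7,9-tetramethylundecanethioate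
Conditions: MeMgBr (1.2 equiv), CuBr·SMe2 (1 mol%), (S)-1-[(RFe)-2-(diphenylphosphino)ferrocenyl]ethyldicyclohexylphosphine (1.2 mol%), t-BuOMe, −75 °C; MeOH then aq. NH4Cl
Reagents that add atoms: methylmagnesium bromide, C[Mg]Br
Why: Fourth catalyst-controlled conjugate addition sets C3 (future C9') and completes the all-syn tetramethyl array; the thioester carbon is the future C7'.

Step 10
Reactants: 14 S-ethyl (3S,5S,7S,9S)-3,5,7,9-tetramethylundecanethioate; 15 (6-carboxyhexyl)triphenylphosphonium bromide
Product: 18 (7Z,10S,12S,14S,16S)-10,12,14,16-tetramethyloctadec-7-enoic acid, via carboxylate ylide 16 (not isolated), via (3S,5S,7S,9S)-3,5,7,9-tetramethylundecanal 17 (not isolated)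
Conditions: i-Bu2AlH, CH2Cl2, −78 °C; aq. potassium sodium tartrate, cold dilute NaOH wash, dry, concentrate; 15, NaN(SiMe3)2 (2.1 equiv), THF, 0 °C, then 17, −78 °C → rt; dilute aq. HCl
Reagents that add atoms: none
Why: Reduction as before, then a Wittig reaction with the non-stabilised ylide 16 (one equivalent of base for the carboxylate, one for the ylide) gives mainly the (Z)-alkene, whose geometry is irrelevant because it is hydrogenated next. This single operation adds C1'–C6' and the carboxyl carbon (future ring C6).

Step 11
Reactants: 18 (7Z,10S,12S,14S,16S)-10,12,14,16-tetramethyloctadec-7-enoic acid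
Product: 19 (10R,12R,14S,16S)-10,12,14,16-tetramethyloctadecanoic acid
Conditions: H2 (1 atm), PtO2 (cat.), EtOAc, rt
Reagents that add atoms: none
Why: Heterogeneous hydrogenation of a disubstituted alkene; PtO2 is chosen over palladium on carbon because it causes less double-bond migration towards the C10 stereocentre. The descriptors at C10 and C12 change from S to R only through the CIP priorities; no centre is touched.

Step 12
Reactants: 19 (10R,12R,14S,16S)-10,12,14,16-tetramethyloctadecanoic acid
Product: 21 (10R,12R,14S,16S)-N-methoxy-N,10,12,14,16-pentamethyloctadecanamide, via acyl imidazole 20 (not isolated)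
Conditions: 1,1'-carbonyldiimidazole, CH2Cl2, rt; then MeNHOMe·HCl, rt
Reagents that add atoms: N,O-dimethylhydroxylamine hydrochloride, CNOC.Cl
Why: Activation of the acid as the acyl imidazole 20 and aminolysis give the Weinreb amide; its chelated tetrahedral adduct prevents over-addition and premature release of the acidic triketone in step 14.

Step 13
Reactants: 22 2,2,6-trimethyl-4H-1,3-dioxin-4-one; 23 propanoyl chloride
Product: 25 2,2-dimethyl-6-(2-oxobutyl)-4H-1,3-dioxin-4-one, via lithium dienolate 24 (not isolated)
Conditions: 22 (2 equiv), LiN(SiMe3)2 (2 equiv), THF, −78 °C; 23 (1 equiv), −78 °C; aq. NH4Cl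
Reagents that add atoms: none
Why: Kinetic γ-deprotonation of 22 gives dienolate 24, which is acylated at its γ-carbon by the acid chloride (vinylogous Claisen acylation). Two equivalents of 24 are used because product 25 is more acidic than 22.

Step 14
Reactants: 25 2,2-dimethyl-6-(2-oxobutyl)-4H-1,3-dioxin-4-one; 21 (10R,12R,14S,16S)-N-methoxy-N,10,12,14,16-pentamethyloctadecanamide
Product: 27 2,2-dimethyl-6-[(13R,15R,17S,19S)-3,13,15,17,19-pentamethyl-2,4-dioxohenicosyl]-4H-1,3-dioxin-4-one (C3 epimers), via dilithium dianion 26 (not isolated)
Conditions: 25 (1.5 equiv), LiN(i-Pr)2 (3.1 equiv), THF, −78 → −40 °C; 21 (1 equiv), −78 → −20 °C; cold dilute aq. HCl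
Reagents that add atoms: none
Why: Double deprotonation of 25, first at the methylene next to the dioxinone and then at the ethyl CH2, gives dianion 26, which reacts at its last-formed and most nucleophilic terminal carbon with the Weinreb amide (Claisen-type acylation of a 1,3-dicarbonyl dianion). Acidic quench collapses the chelate to 27, obtained as epimers at the carbon between the ketones; this carbon becomes sp2 in the next step.

Step 15
Reactants: 27 2,2-dimethyl-6-[(13R,15R,17S,19S)-3,13,15,17,19-pentamethyl-2,4-dioxohenicosyl]-4H-1,3-dioxin-4-one (C3 epimers)
Product: 29 7-hydroxy-2,2,6-trimethyl-5-[(9R,11R,13S,15S)-9,11,13,15-tetramethylheptadecyl]-4H-benzo[d][1,3]dioxin-4-one, via aldol adduct 28 (not isolated)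
Conditions: Et3N (3 equiv), CH2Cl2, rt; dilute aq. HCl wash
Reagents that add atoms: none
Why: Triethylamine reversibly removes a proton from the side-chain C1 methylene between the dioxinone and the C2 ketone; the cross-conjugated dienolate is nucleophilic at the dioxinone α-carbon, which adds to the side-chain C4 ketone and forms the quinone C1–C6 bond. This is the base-mediated aldol aromatisation known for diketo-dioxinones (masked 3,5,7-triketo acids), and it mirrors the folding used by alkylresorcinol-forming polyketide synthases. The ring closes in a 6-(enolexo)-exo-trig mode, the enolate C=C lying outside the new ring and the carbonyl oxygen becoming an exocyclic alkoxide, to give aldol 28. E1cB loss of water from 28 and enolisation of the remaining ring ketone aromatise the ring to 29, so no new stereocentre results and both epimers of 27 converge. The selectivity needed is C–C aldol over O-cyclisation to a 4-pyranone and over Claisen attack on the carboxyl. The acetonide keeps the carboxyl as a non-electrophilic vinylogous ester, and the only six-membered carbocycle available joins the dioxinone α-carbon to the chain ketone, so chain on C6, methyl on C5 and oxygen on C2 and C4 follow from connectivity. The four chain stereocentres have no acidic neighbour and are untouched.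

Step 16
Reactants: 29 7-hydroxy-2,2,6-trimethyl-5-[(9R,11R,13S,15S)-9,11,13,15-tetramethylheptadecyl]-4H-benzo[d][1,3]dioxin-4-one
Product: 31 4-methyl-5-[(9R,11R,13S,15S)-9,11,13,15-tetramethylheptadecyl]benzene-1,3-diol, via resorcylic acid 30 (not isolated)
Conditions: KOH (aq., 20%), 1,4-dioxane (degassed), 100 °C; then aq. HCl to pH 1, 80 °C
Reagents that add atoms: none
Why: Hydroxide opens the aryl acylal with release of acetone to give the salt of the β-resorcylic acid 30; after acidification this undergoes thermal protodecarboxylation through ipso-protonation, activated by the ortho and para hydroxyls. Degassed solvents protect the electron-rich resorcinol from air oxidation.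

Step 17
Reactants: 31 4-methyl-5-[(9R,11R,13S,15S)-9,11,13,15-tetramethylheptadecyl]benzene-1,3-diol
Product: 32 2-hydroxy-5-methyl-6-[(9R,11R,13S,15S)-9,11,13,15-tetramethylheptadecyl]cyclohexa-2,5-diene-1,4-dione
Conditions: (KSO3)2NO (2.5 equiv), aq. KH2PO4, acetone/H2O, 0 °C → rt
Reagents that add atoms: potassium nitrosodisulfonate, [K+].[K+].[O]N(S(=O)(=O)[O-])S(=O)(=O)[O-]
Why: Teuber oxidation: the nitroxyl radical abstracts the phenolic hydrogen, a second equivalent traps the aryloxyl radical at the free carbon para to the C4 hydroxyl (C1, which carried the carboxyl), and loss of imidodisulfonate gives the para-quinone. The C2 hydroxyl remains as the vinylogous acid of 32.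

Step 18
Reactants: 32 2-hydroxy-5-methyl-6-[(9R,11R,13S,15S)-9,11,13,15-tetramethylheptadecyl]cyclohexa-2,5-diene-1,4-dione
Product: 33 2-methoxy-5-methyl-6-[(9R,11R,13S,15S)-9,11,13,15-tetramethylheptadecyl]cyclohexa-2,5-diene-1,4-dione
Conditions: MeOH, H2SO4 (cat.), rt → 40 °C
Reagents that add atoms: methanol, CO
Why: Acid-catalysed addition–elimination of methanol at C2 of the vinylogous acid (Fischer-type etherification of a 2-hydroxy-1,4-benzoquinone); under equilibrating conditions the more stable 2-methoxy-para-quinone forms, not the ortho-quinone ether. The chain stereocentres are not involved.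

## Compound list

1 | 2-(diethoxyphosphoryl)acetic acid | CCOP(=O)(CC(=O)O)OCC | starting material
2 | S-ethyl 2-(diethoxyphosphoryl)ethanethioate | CCOP(=O)(CC(=O)SCC)OCC | intermediate
3 | (E)-pent-2-enoic acid | CC/C=C/C(=O)O | starting material
4 | S-ethyl (E)-pent-2-enethioate | CC/C=C/C(=O)SCC | intermediate
5 | S-ethyl (S)-3-methylpentanethioate | CC[C@H](C)CC(=O)SCC | intermediate
6 | (S)-3-methylpentanal | CC[C@H](C)CC=O | intermediate
7 | S-ethyl (2E,5S)-5-methylhept-2-enethioate | CC[C@H](C)C/C=C/C(=O)SCC | intermediate
8 | S-ethyl (3S,5S)-3,5-dimethylheptanethioate | CC[C@H](C)C[C@H](C)CC(=O)SCC | intermediate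
9 | (3S,5S)-3,5-dimethylheptanal | CC[C@H](C)C[C@H](C)CC=O | intermediate
10 | S-ethyl (2E,5S,7S)-5,7-dimethylnon-2-enethioate | CC[C@H](C)C[C@H](C)C/C=C/C(=O)SCC | intermediate
11 | S-ethyl (3S,5S,7S)-3,5,7-trimethylnonanethioate | CC[C@H](C)C[C@H](C)C[C@H](C)CC(=O)SCC | intermediate
12 | (3S,5S,7S)-3,5,7-trimethylnonanal | CC[C@H](C)C[C@H](C)C[C@H](C)CC=O | intermediate
13 | S-ethyl (2E,5S,7S,9S)-5,7,9-trimethylundec-2-enethioate | CC[C@H](C)C[C@H](C)C[C@H](C)C/C=C/C(=O)SCC | intermediate
14 | S-ethyl (3S,5S,7S,9S)-3,5,7,9-tetramethylundecanethioate | CC[C@H](C)C[C@H](C)C[C@H](C)C[C@H](C)CC(=O)SCC | intermediate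
15 | (6-carboxyhexyl)triphenylphosphonium bromide | [Br-].OC(=O)CCCCCC[P+](c1ccccc1)(c1ccccc1)c1ccccc1 | starting material
16 | sodium 7-(triphenyl-λ5-phosphanylidene)heptanoate (carboxylate ylide) | [Na+].[O-]C(=O)CCCCCC=P(c1ccccc1)(c1ccccc1)c1ccccc1 | intermediate
17 | (3S,5S,7S,9S)-3,5,7,9-tetramethylundecanal | CC[C@H](C)C[C@H](C)C[C@H](C)C[C@H](C)CC=O | intermediate
18 | (7Z,10S,12S,14S,16S)-10,12,14,16-tetramethyloctadec-7-enoic acid | CC[C@H](C)C[C@H](C)C[C@H](C)C[C@H](C)C/C=C\CCCCCC(=O)O | intermediate
19 | (10R,12R,14S,16S)-10,12,14,16-tetramethyloctadecanoic acid | CC[C@H](C)C[C@H](C)C[C@H](C)C[C@H](C)CCCCCCCCC(=O)O | intermediate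
20 | 1-[(10R,12R,14S,16S)-10,12,14,16-tetramethyloctadecanoyl]-1H-imidazole (acyl imidazole) | CC[C@H](C)C[C@H](C)C[C@H](C)C[C@H](C)CCCCCCCCC(=O)n1ccnc1 | intermediate
21 | (10R,12R,14S,16S)-N-methoxy-N,10,12,14,16-pentamethyloctadecanamide | CC[C@H](C)C[C@H](C)C[C@H](C)C[C@H](C)CCCCCCCCC(=O)N(C)OC | intermediate
22 | 2,2,6-trimethyl-4H-1,3-dioxin-4-one | CC1=CC(=O)OC(C)(C)O1 | starting material
23 | propanoyl chloride | CCC(=O)Cl | starting material
24 | lithium 2,2-dimethyl-6-methylidene-6H-1,3-dioxin-4-olate (lithium dienolate) | [Li+].C=C1C=C([O-])OC(C)(C)O1 | intermediate
25 | 2,2-dimethyl-6-(2-oxobutyl)-4H-1,3-dioxin-4-one | CCC(=O)CC1=CC(=O)OC(C)(C)O1 | intermediate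
26 | dilithium 1-(2,2-dimethyl-4-oxido-6H-1,3-dioxin-6-ylidene)but-2-en-2-olate (dilithium dianion of 25) | [Li+].[Li+].CC=C([O-])C=C1C=C([O-])OC(C)(C)O1 | intermediate
27 | 2,2-dimethyl-6-[(13R,15R,17S,19S)-3,13,15,17,19-pentamethyl-2,4-dioxohenicosyl]-4H-1,3-dioxin-4-one (C3 epimers) | CC1(C)OC(=O)C=C(CC(=O)C(C)C(=O)CCCCCCCC[C@@H](C)C[C@@H](C)C[C@@H](C)C[C@@H](C)CC)O1 | intermediate
28 | 5-hydroxy-2,2,6-trimethyl-5-[(9R,11R,13S,15S)-9,11,13,15-tetramethylheptadecyl]-5,6-dihydro-4H-benzo[d][1,3]dioxine-4,7(8H)-dione (aldol adduct, diastereomers at C5 and C6) | CC1(C)OC2=C(C(=O)O1)C(O)(CCCCCCCC[C@@H](C)C[C@@H](C)C[C@@H](C)C[C@@H](C)CC)C(C)C(=O)C2 | intermediate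
29 | 7-hydroxy-2,2,6-trimethyl-5-[(9R,11R,13S,15S)-9,11,13,15-tetramethylheptadecyl]-4H-benzo[d][1,3]dioxin-4-one | CC1(C)Oc2cc(O)c(C)c(CCCCCCCC[C@@H](C)C[C@@H](C)C[C@@H](C)C[C@@H](C)CC)c2C(=O)O1 | intermediate
30 | 4,6-dihydroxy-3-methyl-2-[(9R,11R,13S,15S)-9,11,13,15-tetramethylheptadecyl]benzoic acid (resorcylic acid) | OC(=O)c1c(O)cc(O)c(C)c1CCCCCCCC[C@@H](C)C[C@@H](C)C[C@@H](C)C[C@@H](C)CC | intermediate
31 | 4-methyl-5-[(9R,11R,13S,15S)-9,11,13,15-tetramethylheptadecyl]benzene-1,3-diol | Cc1c(O)cc(O)cc1CCCCCCCC[C@@H](C)C[C@@H](C)C[C@@H](C)C[C@@H](C)CC | intermediate
32 | 2-hydroxy-5-methyl-6-[(9R,11R,13S,15S)-9,11,13,15-tetramethylheptadecyl]cyclohexa-2,5-diene-1,4-dione | CC1=C(CCCCCCCC[C@@H](C)C[C@@H](C)C[C@@H](C)C[C@@H](C)CC)C(=O)C(O)=CC1=O | intermediate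
33 | 2-methoxy-5-methyl-6-[(9R,11R,13S,15S)-9,11,13,15-tetramethylheptadecyl]cyclohexa-2,5-diene-1,4-dione | CC[C@H](C)C[C@H](C)C[C@H](C)C[C@H](C)CCCCCCCCC1=C(C)C(=O)C=C(OC)C1=O | target

## Step count and least certain steps

Total step count: 18. Longest linear sequence: 16 steps, from 3 to 33 through steps 2–12 and 14–18. Steps 1 and 13 are side branches.

Step 15 (key step). The aldol closure may be slow, because the dioxinone α-carbon has to attack a ketone flanked by a tertiary, methyl-bearing carbon. Retro-aldol reaction, or O-cyclisation of the diketone enol onto the dioxinone (pyranone formation with opening of the acetal), could then compete with dehydration and aromatisation. The fallback sets out from 27 and changes the substrate class. Heating 27 in toluene with methanol (about 110 °C) releases acetone by retro-[4+2] fragmentation, and the acyl ketene is trapped as methyl (16R,18R,20S,22S)-6,16,18,20,22-pentamethyl-3,5,7-trioxotetracosanoate F1. Treatment of F1 with Cs2CO3 in methanol and then acid closes the same C1–C6 bond by aldol condensation of the open-chain triketo ester and gives methyl 4,6-dihydroxy-3-methyl-2-[(9R,11R,13S,15S)-9,11,13,15-tetramethylheptadecyl]benzoate F2. Saponification and decarboxylation of F2 (aq. KOH, then acid and heat) return to the route at 31.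

Step 14. Proton transfer may win over C–C bond formation: the basic dianion can enolise 21, and the attacking terminal carbon is secondary because it carries the methyl. Reaction at oxygen or at the internal carbon of the dianion is a further risk. The fallback sets out from 21 and replaces acylation by aldol addition and oxidation. Reduction of 21 with i-Bu2AlH (THF, −78 °C) gives (10R,12R,14S,16S)-10,12,14,16-tetramethyloctadecanal F3. Addition of dianion 26 to this far more electrophilic aldehyde gives 6-[(13R,15R,17S,19S)-4-hydroxy-3,13,15,17,19-pentamethyl-2-oxohenicosyl]-2,2-dimethyl-4H-1,3-dioxin-4-one F4 as a diastereomer mixture. Dess–Martin oxidation of the β-hydroxy ketone F4 returns to the route at 27.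

Step 17. The hydroxyquinone formed is itself electron-rich and acidic, so over-oxidation, radical coupling and attack at C3 (between the two oxygens) may erode the material. Slow transfer of the lipophilic substrate to the aqueous radical adds to this. The fallback sets out from 31 and reverses the order of methylation and oxidation. Mono-O-methylation (Me2SO4, 1 equiv, K2CO3, acetone) should favour the less hindered hydroxyl and give 5-methoxy-2-methyl-3-[(9R,11R,13S,15S)-9,11,13,15-tetramethylheptadecyl]phenol F5. F5 would have to be separated by chromatography from its regioisomer and the diether; these can be recycled by demethylation. Oxidation of F5 with (KSO3)2NO under phase-transfer conditions (CH2Cl2/water) then occurs para to the only free hydroxyl and gives the non-acidic, more stable methoxyquinone directly. This rejoins the route at 33 and bypasses 32.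

Step 3 (and, for the same reason, steps 5, 7 and 9). Enantioface discrimination may be incomplete or of the wrong sense, because the ethyl substituent and the incoming methyl differ little in size and an uncatalysed background addition gives racemate. Such an error cannot be removed later, since all downstream compounds are oils. The fallback sets out from 3 and uses auxiliary control with separable diastereomers. The mixed pivalic anhydride of 3 is coupled with lithiated (R)-4-phenyloxazolidin-2-one to give (R)-3-[(E)-pent-2-enoyl]-4-phenyloxazolidin-2-one F6. Conjugate addition of the methylcopper reagent from MeMgBr and CuBr·SMe2 (THF/Me2S, −40 °C) takes place anti to the phenyl group of the chelated s-cis imide and gives (R)-3-[(S)-3-methylpentanoyl]-4-phenyloxazolidin-2-one F7, which is purified as a single diastereomer. Cleavage of F7 with lithium ethanethiolate (EtSH, n-BuLi, THF, 0 °C) returns to the route at 5 and frees the auxiliary.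

## Further compounds

F1 | step 15 | methyl (16R,18R,20S,22S)-6,16,18,20,22-pentamethyl-3,5,7-trioxotetracosanoate (C6 epimers) | COC(=O)CC(=O)CC(=O)C(C)C(=O)CCCCCCCC[C@@H](C)C[C@@H](C)C[C@@H](C)C[C@@H](C)CC
F2 | step 15 | methyl 4,6-dihydroxy-3-methyl-2-[(9R,11R,13S,15S)-9,11,13,15-tetramethylheptadecyl]benzoate | COC(=O)c1c(O)cc(O)c(C)c1CCCCCCCC[C@@H](C)C[C@@H](C)C[C@@H](C)C[C@@H](C)CC
F3 | step 14 | (10R,12R,14S,16S)-10,12,14,16-tetramethyloctadecanal | CC[C@H](C)C[C@H](C)C[C@H](C)C[C@H](C)CCCCCCCCC=O
F4 | step 14 | 6-[(13R,15R,17S,19S)-4-hydroxy-3,13,15,17,19-pentamethyl-2-oxohenicosyl]-2,2-dimethyl-4H-1,3-dioxin-4-one (diastereomers at C3 and C4) | CC1(C)OC(=O)C=C(CC(=O)C(C)C(O)CCCCCCCC[C@@H](C)C[C@@H](C)C[C@@H](C)C[C@@H](C)CC)O1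
F5 | step 17 | 5-methoxy-2-methyl-3-[(9R,11R,13S,15S)-9,11,13,15-tetramethylheptadecyl]phenol | COc1cc(O)c(C)c(CCCCCCCC[C@@H](C)C[C@@H](C)C[C@@H](C)C[C@@H](C)CC)c1
F6 | step 3 | (R)-3-[(E)-pent-2-enoyl]-4-phenyloxazolidin-2-one | CC/C=C/C(=O)N1[C@H](c2ccccc2)COC1=O
F7 | step 3 | (R)-3-[(S)-3-methylpentanoyl]-4-phenyloxazolidin-2-one | CC[C@H](C)CC(=O)N1[C@H](c2ccccc2)COC1=O
A1 | alternative 1 | all-cis-2,4,6-trimethylcyclohexanone (meso) | O=C1[C@@H](C)C[C@@H](C)C[C@H]1C
A2 | alternative 1 | (3S,5R,7R)-3,5,7-trimethyloxepan-2-one | O=C1[C@@H](C)C[C@@H](C)C[C@@H](C)O1
A3 | alternative 2 | diethylzinc | CC[Zn]CC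
A4 | alternative 2 | propene | CC=C
A5 | alternative 2 | (2S,4S,6S,8S)-1-iodo-2,4,6,8-tetramethyldecane | CC[C@H](C)C[C@H](C)C[C@H](C)C[C@H](C)CI
A6 | alternative 3 | 3-methoxycyclobut-3-ene-1,2-dione | COC1=CC(=O)C1=O
A7 | alternative 3 | 4-hydroxy-3-methoxy-4-[(2E,12R,14R,16S,18S)-12,14,16,18-tetramethylicos-2-en-3-yl]cyclobut-2-en-1-one (carbinol epimers) | COC1=CC(=O)C1(O)/C(CCCCCCCC[C@@H](C)C[C@@H](C)C[C@@H](C)C[C@@H](C)CC)=C/C
A8 | alternative 3 | 2-methoxy-5-methyl-6-[(9R,11R,13S,15S)-9,11,13,15-tetramethylheptadecyl]benzene-1,4-diol | COc1cc(O)c(C)c(CCCCCCCC[C@@H](C)C[C@@H](C)C[C@@H](C)C[C@@H](C)CC)c1O
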